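## Retrosynthetic overview

1. Target 14 ⇐ dihydropyridine 11 by one closing hydrogenation (C=C saturation, loss of N-Cbz, O-Cbz and O-Bn, reductive N-methylation). The piperidine ring is formed last.
2. 11 ⇐ pyridine + benzyl chloroformate + flavanon-6-ylzinc 9 by Ni-catalysed enantioselective 1,2-arylation of the in situ N-acylpyridinium. This dearomatisation makes the C6–C2′ bond and the (R) centre in one step.
3. 9 ⇐ iodide 7 ⇐ 5-OH-directed C6 iodination of 7-O-benzyl pinocembrin 3, then 5-O-Cbz protection.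
4. The chromanone ring and its (2S) centre are bought as (2S)-pinocembrin. Ring order: chromanone (given) → dihydropyridine → piperidine.

Assumption: (2S)-pinocembrin (CAS 480-39-7) is bought as the single enantiomer and its ee is checked by chiral HPLC. Reagents that leave no non-hydrogen atom in a product (PPh3, DIAD, Et3N, Zn, H2, catalysts) are given under Conditions and are not numbered.

## Route

Step 1
Reactants: 1 (2S)-pinocembrin; 2 benzyl alcohol
Product: 3 (2S)-7-(benzyloxy)-5-hydroxy-2-phenylchroman-4-one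
Conditions: BnOH (1.1 equiv), PPh3 (1.2 equiv), DIAD (1.2 equiv), THF, 0 °C → rt
Reagents that add atoms: benzyl alcohol, OCc1ccccc1
Why: Mitsunobu etherification alkylates only the acidic, non-chelated 7-OH (the 5-OH is locked in a hydrogen bond to C4=O) under neutral conditions, so no base-driven retro-oxa-Michael opening can scramble the (2S) centre.

Step 2
Reactants: 3 (2S)-7-(benzyloxy)-5-hydroxy-2-phenylchroman-4-one; 4 N-iodosuccinimide
Product: 5 (2S)-7-(benzyloxy)-5-hydroxy-6-iodo-2-phenylchroman-4-one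
Conditions: NIS (1.05 equiv), DMF, 0 °C → rt, dark
Reagents that add atoms: N-iodosuccinimide, O=C1CCC(=O)N1I
Why: Electrophilic aromatic iodination with NIS goes ortho to the free, chelated 5-OH when O7 is alkylated (C6, not C8), the selectivity known for 5-hydroxy-7-alkoxy flavonoids, and the neutral medium leaves C2 untouched.

Step 3
Reactants: 5 (2S)-7-(benzyloxy)-5-hydroxy-6-iodo-2-phenylchroman-4-one; 6 benzyl chloroformate
Product: 7 benzyl (2S)-7-(benzyloxy)-6-iodo-4-oxo-2-phenylchroman-5-yl carbonate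
Conditions: CbzCl (1.5 equiv), Et3N (2 equiv), DMAP (10 mol%), CH2Cl2, 0 °C → rt
Reagents that add atoms: benzyl chloroformate, O=C(Cl)OCc1ccccc1
Why: DMAP-catalysed O-acylation with a chloroformate masks the last acidic proton as a hydrogenolysable benzyl carbonate under mild amine-base conditions that do not affect C2, and the carbonate carbonyl later assists zinc insertion at the adjacent C–I bond.

Step 4
Reactants: 7 benzyl (2S)-7-(benzyloxy)-6-iodo-4-oxo-2-phenylchroman-5-yl carbonate; 8 pyridine; 6 benzyl chloroformate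
Product: 11 benzyl (2R)-2-[(2S)-7-(benzyloxy)-5-{[(benzyloxy)carbonyl]oxy}-4-oxo-2-phenylchroman-6-yl]pyridine-1(2H)-carboxylate, via arylzinc iodide 9 (not isolated), via N-Cbz-pyridinium chloride 10 (not isolated)
Conditions: (i) Zn dust (3 equiv, activated with BrCH2CH2Br/TMSCl), LiCl (1.5 equiv), THF, 25–40 °C; (ii) add to pyridine (3.3 equiv)/CbzCl (3.0 equiv) premixed in THF at −40 °C, Ni(acac)2 (10 mol%), chiral BINOL-derived phosphoramidite (20 mol%, the antipode that gives (R) at C2′), −40 → 0 °C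
Reagents that add atoms: pyridine, c1ccncc1; benzyl chloroformate, O=C(Cl)OCc1ccccc1
Why: LiCl-mediated direct zinc insertion tolerates ketone, carbonate and benzyl ether, and the Ni-catalysed enantioselective 1,2-arylation of the N-acylpyridinium ion formed in situ (a dearomatising Negishi-type coupling known for arylzinc halides) makes the C6–C2′ bond and sets C2′ as (R) by ligand control; the ligand antipode is fixed in a model run with 2,6-dimethoxyphenylzinc iodide, because the remote (2S) centre gives no bias and the di-ortho-substituted zinc reagent lies outside the tested scope.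

Step 5
Reactants: 11 benzyl (2R)-2-[(2S)-7-(benzyloxy)-5-{[(benzyloxy)carbonyl]oxy}-4-oxo-2-phenylchroman-6-yl]pyridine-1(2H)-carboxylate; 12 formaldehyde
Product: 14 (2S)-5,7-dihydroxy-6-[(2R)-1-methylpiperidin-2-yl]-2-phenylchroman-4-one, via N-H piperidine 13 (not isolated)
Conditions: (i) H2 (1 atm), 10% Pd/C, EtOAc–MeOH 1:1, rt; (ii) then 37% aq. HCHO (1.2 equiv), AcOH (2 equiv), H2 (1 atm), rt; filter, brief NaHCO3 work-up, store as the hydrochloride
Reagents that add atoms: formaldehyde, C=O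
Why: Pd-catalysed hydrogenation saturates the diene and hydrogenolyses N-Cbz, O-Cbz and O-Bn to the secondary amine 13, which is reductively methylated in the same flask (reductive amination with HCHO/H2), while the sp3 centres C2′ (R) and C2 (S) are not touched and the weakly acidic medium suppresses retro-oxa-Michael epimerisation.

## Compound list

1 | (2S)-pinocembrin, (2S)-5,7-dihydroxy-2-phenylchroman-4-one | O=C1C[C@@H](c2ccccc2)Oc2cc(O)cc(O)c12 | starting material
2 | benzyl alcohol | OCc1ccccc1 | starting material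
3 | (2S)-7-(benzyloxy)-5-hydroxy-2-phenylchroman-4-one | O=C1C[C@@H](c2ccccc2)Oc2cc(OCc3ccccc3)cc(O)c12 | intermediate
4 | N-iodosuccinimide | O=C1CCC(=O)N1I | starting material
5 | (2S)-7-(benzyloxy)-5-hydroxy-6-iodo-2-phenylchroman-4-one | O=C1C[C@@H](c2ccccc2)Oc2cc(OCc3ccccc3)c(I)c(O)c12 | intermediate
6 | benzyl chloroformate | O=C(Cl)OCc1ccccc1 | starting material
7 | benzyl (2S)-7-(benzyloxy)-6-iodo-4-oxo-2-phenylchroman-5-yl carbonate | O=C1C[C@@H](c2ccccc2)Oc2cc(OCc3ccccc3)c(I)c(OC(=O)OCc3ccccc3)c12 | intermediate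
8 | pyridine | c1ccncc1 | starting material
9 | {(2S)-7-(benzyloxy)-5-{[(benzyloxy)carbonyl]oxy}-4-oxo-2-phenylchroman-6-yl}zinc iodide (LiCl complex) | O=C1C[C@@H](c2ccccc2)Oc2cc(OCc3ccccc3)c([Zn]I)c(OC(=O)OCc3ccccc3)c12 | intermediate
10 | 1-[(benzyloxy)carbonyl]pyridin-1-ium chloride | O=C(OCc1ccccc1)[n+]1ccccc1.[Cl-] | intermediate
11 | benzyl (2R)-2-[(2S)-7-(benzyloxy)-5-{[(benzyloxy)carbonyl]oxy}-4-oxo-2-phenylchroman-6-yl]pyridine-1(2H)-carboxylate | O=C(OCc1ccccc1)N1C=CC=C[C@@H]1c1c(OCc2ccccc2)cc2c(c1OC(=O)OCc1ccccc1)C(=O)C[C@@H](c1ccccc1)O2 | intermediate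
12 | formaldehyde | C=O | starting material
13 | (2S)-5,7-dihydroxy-2-phenyl-6-[(2R)-piperidin-2-yl]chroman-4-one | N1CCCC[C@@H]1c1c(O)cc2c(c1O)C(=O)C[C@@H](c1ccccc1)O2 | intermediate
14 | (2S)-5,7-dihydroxy-6-[(2R)-1-methylpiperidin-2-yl]-2-phenylchroman-4-one | CN1CCCC[C@@H]1c1c(O)cc2c(c1O)C(=O)C[C@@H](c1ccccc1)O2 | target

## Step count and risks

Total step count: 5. Longest linear sequence: 5 (1 → 3 → 5 → 7 → 11 → 14).

**Most likely to fail, 1: step 4.** The zinc reagent is electron-rich, flanked by two ortho oxygens and carries a ketone. Insertion may be slow, and the hindered nucleophile may give low conversion or low ee in the nickel arylation. The fallback sets out from 9 (made from 7 as in step 4) and comes back at 14. Negishi coupling of 9 with 2-bromopyridine (Pd2(dba)3/XPhos, THF, 50 °C) gives benzyl (2S)-7-(benzyloxy)-4-oxo-2-phenyl-6-(pyridin-2-yl)chroman-5-yl carbonate F1. Methyl triflate (CH2Cl2, 0 °C) turns it into 2-[(2S)-7-(benzyloxy)-5-{[(benzyloxy)carbonyl]oxy}-4-oxo-2-phenylchroman-6-yl]-1-methylpyridin-1-ium triflate F2. Ir-catalysed asymmetric hydrogenation of this pyridinium ([Ir(cod)Cl]2, chiral bisphosphine, H2 50 bar) gives benzyl (2S)-7-(benzyloxy)-6-[(2R)-1-methylpiperidin-2-yl]-4-oxo-2-phenylchroman-5-yl carbonate F3. H2 over Pd/C then removes the benzyl and Cbz groups to give 14. Here the stereocentre is set by hydrogenation and the N-methyl comes from the alkylating agent, so no formaldehyde is needed.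

**Most likely to fail, 2: step 2.** The C6/C8 selectivity may be lower on the flavanone than on flavones, and over-iodination is possible. The fallback sets out from 3 and comes back at 14. C8 is blocked instead of avoided, and the differentiation is moved to the metalation.
- NBS (2.1 equiv, DMF) gives (2S)-7-(benzyloxy)-6,8-dibromo-5-hydroxy-2-phenylchroman-4-one F4.
- CbzCl/Et3N/DMAP gives benzyl (2S)-7-(benzyloxy)-6,8-dibromo-4-oxo-2-phenylchroman-5-yl carbonate F5.
- Carbonate-directed zinc insertion (Zn, LiCl, THF, 40–50 °C) into the C6–Br bond gives {(2S)-7-(benzyloxy)-5-{[(benzyloxy)carbonyl]oxy}-8-bromo-4-oxo-2-phenylchroman-6-yl}zinc bromide F6.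
- Coupling of F6 with 10 under the nickel conditions of step 4 gives benzyl (2R)-2-[(2S)-7-(benzyloxy)-5-{[(benzyloxy)carbonyl]oxy}-8-bromo-4-oxo-2-phenylchroman-6-yl]pyridine-1(2H)-carboxylate F7.
- The conditions of step 5 with Et3N (1.1 equiv) in the first stage also remove the C8 bromide and lead through 13 to 14.

**Most likely to fail, 3: step 5.** Formaldehyde may attack C8 of the free 5,7-dihydroxy ring (Mannich or hydroxymethylation), and the basic amine may epimerise C2. The fallback sets out from 11 and comes back at 14. The nitrogen is methylated while O7 is still benzylated.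
- Hydrogenation over pyridine-poisoned Pd/C (H2 1 atm, MeOH) saturates the diene and cleaves N-Cbz and O-Cbz but spares the aryl benzyl ether, giving (2S)-7-(benzyloxy)-5-hydroxy-2-phenyl-6-[(2R)-piperidin-2-yl]chroman-4-one F8.
- HCHO/AcOH under H2 in the same flask gives (2S)-7-(benzyloxy)-5-hydroxy-6-[(2R)-1-methylpiperidin-2-yl]-2-phenylchroman-4-one F9.
- A separate debenzylation (H2, Pd(OH)2/C, EtOAc, no formaldehyde present) gives 14.

## Further compounds

F1 | step 4 | benzyl (2S)-7-(benzyloxy)-4-oxo-2-phenyl-6-(pyridin-2-yl)chroman-5-yl carbonate | O=C1C[C@@H](c2ccccc2)Oc2cc(OCc3ccccc3)c(-c3ccccn3)c(OC(=O)OCc3ccccc3)c12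
F2 | step 4 | 2-[(2S)-7-(benzyloxy)-5-{[(benzyloxy)carbonyl]oxy}-4-oxo-2-phenylchroman-6-yl]-1-methylpyridin-1-ium trifluoromethanesulfonate | C[n+]1ccccc1-c1c(OCc2ccccc2)cc2c(c1OC(=O)OCc1ccccc1)C(=O)C[C@@H](c1ccccc1)O2.[O-]S(=O)(=O)C(F)(F)F
F3 | step 4 | benzyl (2S)-7-(benzyloxy)-6-[(2R)-1-methylpiperidin-2-yl]-4-oxo-2-phenylchroman-5-yl carbonate | CN1CCCC[C@@H]1c1c(OCc2ccccc2)cc2c(c1OC(=O)OCc1ccccc1)C(=O)C[C@@H](c1ccccc1)O2
F4 | step 2 | (2S)-7-(benzyloxy)-6,8-dibromo-5-hydroxy-2-phenylchroman-4-one | O=C1C[C@@H](c2ccccc2)Oc2c(Br)c(OCc3ccccc3)c(Br)c(O)c12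
F5 | step 2 | benzyl (2S)-7-(benzyloxy)-6,8-dibromo-4-oxo-2-phenylchroman-5-yl carbonate | O=C1C[C@@H](c2ccccc2)Oc2c(Br)c(OCc3ccccc3)c(Br)c(OC(=O)OCc3ccccc3)c12
F6 | step 2 | {(2S)-7-(benzyloxy)-5-{[(benzyloxy)carbonyl]oxy}-8-bromo-4-oxo-2-phenylchroman-6-yl}zinc bromide | O=C1C[C@@H](c2ccccc2)Oc2c(Br)c(OCc3ccccc3)c([Zn]Br)c(OC(=O)OCc3ccccc3)c12
F7 | step 2 | benzyl (2R)-2-[(2S)-7-(benzyloxy)-5-{[(benzyloxy)carbonyl]oxy}-8-bromo-4-oxo-2-phenylchroman-6-yl]pyridine-1(2H)-carboxylate | O=C(OCc1ccccc1)N1C=CC=C[C@@H]1c1c(OCc2ccccc2)c(Br)c2c(c1OC(=O)OCc1ccccc1)C(=O)C[C@@H](c1ccccc1)O2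
F8 | step 5 | (2S)-7-(benzyloxy)-5-hydroxy-2-phenyl-6-[(2R)-piperidin-2-yl]chroman-4-one | N1CCCC[C@@H]1c1c(OCc2ccccc2)cc2c(c1O)C(=O)C[C@@H](c1ccccc1)O2
F9 | step 5 | (2S)-7-(benzyloxy)-5-hydroxy-6-[(2R)-1-methylpiperidin-2-yl]-2-phenylchroman-4-one | CN1CCCC[C@@H]1c1c(OCc2ccccc2)cc2c(c1O)C(=O)C[C@@H](c1ccccc1)O2
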